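## Retrosynthetic overview

1. Ester C–O bond: target 21 ⇒ acid 18 + (R)-glycidyl acetate 20 (the acid opens the epoxide CH2). Side chain: enol triflate 14 (from ketone 13) + Grignard reagent 16, by iron-catalysed Kumada coupling.
2. Ring B: one iron-hydride radical cascade joins vinylcyclopropane 9 and acrolein 10 in a formal [3+3] annulation. It makes C7–C8 (acrolein C-3 to the former cyclopropane CH2) and C4a–C5 (acrolein C-1 to the ring-fusion carbon) of the decalin.
3. Enabling feature: the strained C6–C7 bond of the cyclopropane fused to ring A in 9 (a bicyclo[4.1.0]hept-4-ene), allylic to the C4=C5 alkene. A radical at C-5 opens it and frees C-7, then C-6, as 1,3-related radical sites.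
4. Cyclopropane: hydroxyl-directed Simmons–Smith reaction on allylic alcohol 5 fixes the quaternary C-8a. Ring A: asymmetric Michael/aldol annulation of methyl acetoacetate 1 with (E)-hex-4-en-3-one 2.
5. Ring order: ring A (step 1), cyclopropane (step 3, sacrificed in step 7), ring B (step 7).

Key step: step 7

Assumption: of the two pseudo-enantiomeric cinchona primary amines, the one that gives the (3R)-Michael adduct 3 is meant; 9-amino-9-deoxy-epi-quinine is written for it and would be exchanged for the quinidine-derived catalyst if the facial sense proves opposite.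

## Route

Step 1
Reactants: 1 methyl acetoacetate; 2 (E)-hex-4-en-3-one
Product: 4 methyl (1S,6R)-2,3,6-trimethyl-4-oxocyclohex-2-ene-1-carboxylate, via Michael adduct 3 (not isolated)
Conditions: 9-amino-9-deoxy-epi-quinine (10 mol%), CF3CO2H (20 mol%), THF, rt; then TsOH·H2O (10 mol%), PhMe, 80 °C
Reagents that add atoms: none
Why: iminium activation of the enone by the chiral primary amine should let the acetoacetate add to one face of the β-carbon (organocatalytic asymmetric Michael addition, sets C-6); acid then closes ring A by intramolecular aldol condensation (Robinson-type annulation) and should equilibrate C-1 through the dienol to the trans ester.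

Step 2
Reactants: 4 methyl (1S,6R)-2,3,6-trimethyl-4-oxocyclohex-2-ene-1-carboxylate
Product: 5 methyl (1S,4S,6R)-4-hydroxy-2,3,6-trimethylcyclohex-2-ene-1-carboxylate
Conditions: NaBH4, CeCl3·7H2O, MeOH, −40 °C
Reagents that add atoms: none
Why: Luche reduction is 1,2-selective, and axial hydride delivery to the half-chair should place the hydroxyl cis to the 6-methyl, as in the reduction of carvone to cis-carveol.

Step 3
Reactants: 5 methyl (1S,4S,6R)-4-hydroxy-2,3,6-trimethylcyclohex-2-ene-1-carboxylate
Product: 6 methyl (1R,2S,3R,5S,6R)-5-hydroxy-1,3,6-trimethylbicyclo[4.1.0]heptane-2-carboxylate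
Conditions: Et2Zn, CH2I2, CH2Cl2, 0 °C to rt
Reagents that add atoms: diiodomethane, ICI
Why: in the hydroxyl-directed Simmons–Smith cyclopropanation the zinc alkoxide should deliver CH2 to its own face of the electron-rich tetrasubstituted alkene, which sets both quaternary carbons with the CH2 syn to the hydroxyl and anti to the ester.

Step 4
Reactants: 6 methyl (1R,2S,3R,5S,6R)-5-hydroxy-1,3,6-trimethylbicyclo[4.1.0]heptane-2-carboxylate
Product: 7 methyl (1R,2S,3R,6R)-1,3,6-trimethyl-5-oxobicyclo[4.1.0]heptane-2-carboxylate
Conditions: Dess–Martin periodinane, CH2Cl2, rt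
Reagents that add atoms: none
Why: Dess–Martin oxidation of the secondary alcohol is mild and non-acidic enough to leave the cyclopropyl carbinol skeleton intact.

Step 5
Reactants: 7 methyl (1R,2S,3R,6R)-1,3,6-trimethyl-5-oxobicyclo[4.1.0]heptane-2-carboxylate
Product: 8 methyl (1R,2S,3R,6R)-1,3,6-trimethyl-5-{[(trifluoromethyl)sulfonyl]oxy}bicyclo[4.1.0]hept-4-ene-2-carboxylate
Conditions: KN(SiMe3)2, THF, −78 °C; PhNTf2, −78 to 0 °C
Reagents that add atoms: N-phenylbis(trifluoromethanesulfonimide), O=S(=O)(N(c1ccccc1)S(=O)(=O)C(F)(F)F)C(F)(F)F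
Why: kinetic enolate formation and O-triflation can only go toward C-4, because the other α-carbon is the quaternary cyclopropane carbon and the ketone α-CH2 is more acidic and less hindered than the ester α-CH.

Step 6
Reactants: 8 methyl (1R,2S,3R,6R)-1,3,6-trimethyl-5-{[(trifluoromethyl)sulfonyl]oxy}bicyclo[4.1.0]hept-4-ene-2-carboxylate
Product: 9 methyl (1R,2S,3R,6S)-1,3,6-trimethylbicyclo[4.1.0]hept-4-ene-2-carboxylate
Conditions: Pd(OAc)2 (5 mol%), PPh3 (10 mol%), HCO2H, Bu3N, DMF, 60 °C
Reagents that add atoms: none
Why: palladium-catalysed formate reduction of an alkenyl triflate (oxidative addition, decarboxylation of formate to a palladium hydride, reductive elimination) should give the vinylcyclopropane without touching the three-membered ring.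

Step 7
Reactants: 9 methyl (1R,2S,3R,6S)-1,3,6-trimethylbicyclo[4.1.0]hept-4-ene-2-carboxylate; 10 acrolein
Product: 12 methyl (1S,2R,4aS,8aR)-5-hydroxy-2,4a,8a-trimethyldecahydronaphthalene-1-carboxylate, via ring-opened aldehyde 11 (not isolated)
Conditions: Fe(acac)3 (30 mol%), PhSiH3 (3 equiv), acrolein (1.3 equiv, syringe pump), EtOH/(CH2OH)2 5:1, 0 to 60 °C
Reagents that add atoms: none
Why: Proposed new method: a hydridoiron species formed from Fe(acac)3 and PhSiH3 gives a hydrogen atom to C-4 of 9, the cyclopropylcarbinyl radical at C-5 opens the exocyclic C6–C7 bond, the primary C-7 radical adds to the β-carbon of acrolein (Giese addition) and reduction and protonation of the α-formyl radical give aldehyde 11 with a new C5=C6 alkene; a second, Markovnikov hydrogen atom transfer to that alkene gives the tertiary radical at C-6, which adds to the formyl carbon, and the alkoxy radical is reduced to 12. The closest known reaction types are the iron-hydride reductive coupling of alkenes with acceptor alkenes, the radical-clock opening of vinylcyclopropanes under hydrogen atom transfer and the hydrogen-atom-transfer-initiated reductive cyclization of alkenes onto carbonyl groups; their union into a formal [3+3] annulation of a vinylcyclopropane with an enal is not known. Ring B is closed by a 6-exo-trig radical addition to the C=O group. The quaternary C-4a should be set cis to C-8a because the tether on the neighbouring quaternary carbon closes a chair-like transition state on its own face, while a trans fusion would force both angular methyls to be diaxial; the carbinol carbon forms as a mixture that step 8 removes. The step needs (a) hydrogen delivery to C-4 and not C-5, which the cyclopropyl stabilization of the C-5 radical and the crowding at C-5 should secure, (b) cleavage of the exocyclic and not the ring-fusion cyclopropane bond, favoured by orbital overlap and by fast capture of the unhindered primary radical, and (c) ring closure of the tertiary radical before it meets free acrolein, which slow addition of acrolein should secure.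

Step 8
Reactants: 12 methyl (1S,2R,4aS,8aR)-5-hydroxy-2,4a,8a-trimethyldecahydronaphthalene-1-carboxylate
Product: 13 methyl (1S,2R,4aS,8aR)-2,4a,8a-trimethyl-5-oxodecahydronaphthalene-1-carboxylate
Conditions: Dess–Martin periodinane, CH2Cl2, rt
Reagents that add atoms: none
Why: Dess–Martin oxidation converges both carbinol epimers on one ketone and leaves the hindered methyl ester untouched.

Step 9
Reactants: 13 methyl (1S,2R,4aS,8aR)-2,4a,8a-trimethyl-5-oxodecahydronaphthalene-1-carboxylate
Product: 14 methyl (1S,2R,4aS,8aR)-2,4a,8a-trimethyl-5-{[(trifluoromethyl)sulfonyl]oxy}-1,2,3,4,4a,7,8,8a-octahydronaphthalene-1-carboxylate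
Conditions: KN(SiMe3)2, THF, −78 °C; PhNTf2, −78 to 0 °C
Reagents that add atoms: N-phenylbis(trifluoromethanesulfonimide), O=S(=O)(N(c1ccccc1)S(=O)(=O)C(F)(F)F)C(F)(F)F
Why: the ketone can enolize only toward C-6 because C-4a is quaternary, so enolate O-triflation fixes the ring B double bond in the position the target needs.

Step 10
Reactants: 14 methyl (1S,2R,4aS,8aR)-2,4a,8a-trimethyl-5-{[(trifluoromethyl)sulfonyl]oxy}-1,2,3,4,4a,7,8,8a-octahydronaphthalene-1-carboxylate; 15 5-bromo-2-methylpent-2-ene
Product: 17 methyl (1S,2R,4aR,8aR)-2,4a,8a-trimethyl-5-(4-methylpent-3-en-1-yl)-1,2,3,4,4a,7,8,8a-octahydronaphthalene-1-carboxylate, via Grignard reagent 16 (not isolated)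
Conditions: 15, Mg, THF, rt; then 14, Fe(acac)3 (5 mol%), THF/NMP, −30 to 0 °C
Reagents that add atoms: none
Why: iron-catalysed Kumada coupling of an alkyl Grignard reagent with an alkenyl triflate is fast at low temperature, should tolerate the hindered ester and forms the sp2–sp3 bond without moving the double bond.

Step 11
Reactants: 17 methyl (1S,2R,4aR,8aR)-2,4a,8a-trimethyl-5-(4-methylpent-3-en-1-yl)-1,2,3,4,4a,7,8,8a-octahydronaphthalene-1-carboxylate
Product: 18 (1S,2R,4aR,8aR)-2,4a,8a-trimethyl-5-(4-methylpent-3-en-1-yl)-1,2,3,4,4a,7,8,8a-octahydronaphthalene-1-carboxylic acid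
Conditions: LiI, DMF, 120 °C; then 1 M HCl
Reagents that add atoms: none
Why: iodide attacks the methyl carbon (nucleophilic dealkylation of a methyl ester), so the hindered acyl carbon is not involved, C-1 should not epimerize and both alkenes are spared from acid.

Step 12
Reactants: 19 (S)-glycidol
Product: 20 (R)-glycidyl acetate
Conditions: Ac2O, Et3N, DMAP (cat.), CH2Cl2, 0 °C
Reagents that add atoms: acetic anhydride, CC(=O)OC(C)=O
Why: DMAP-catalysed O-acetylation of the primary alcohol leaves the epoxide and its stereocenter untouched (the descriptor changes from S to R only through the priority rules).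

Step 13
Reactants: 18 (1S,2R,4aR,8aR)-2,4a,8a-trimethyl-5-(4-methylpent-3-en-1-yl)-1,2,3,4,4a,7,8,8a-octahydronaphthalene-1-carboxylic acid; 20 (R)-glycidyl acetate
Product: 21 (2S)-3-(acetyloxy)-2-hydroxypropyl (1S,2R,4aR,8aR)-2,4a,8a-trimethyl-5-(4-methylpent-3-en-1-yl)-1,2,3,4,4a,7,8,8a-octahydronaphthalene-1-carboxylate
Conditions: Bu4NBr (10 mol%), PhMe, 80 °C
Reagents that add atoms: none
Why: halide-catalysed ring opening of a terminal epoxide by a carboxylic acid occurs at the CH2 terminus, so the ester, the free secondary hydroxyl and the acetate should arise in one step with the glycerol stereocenter untouched.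

## Compound list

1 | methyl acetoacetate | COC(=O)CC(C)=O | starting material
2 | (E)-hex-4-en-3-one | CCC(=O)/C=C/C | starting material
3 | methyl (3R)-2-acetyl-3-methyl-5-oxoheptanoate (Michael adduct, C-2 epimers) | CCC(=O)C[C@@H](C)C(C(C)=O)C(=O)OC | intermediate
4 | methyl (1S,6R)-2,3,6-trimethyl-4-oxocyclohex-2-ene-1-carboxylate (ester trans to 6-methyl) | COC(=O)[C@H]1[C@H](C)CC(=O)C(C)=C1C | intermediate
5 | methyl (1S,4S,6R)-4-hydroxy-2,3,6-trimethylcyclohex-2-ene-1-carboxylate (hydroxyl cis to 6-methyl) | COC(=O)[C@H]1[C@H](C)C[C@H](O)C(C)=C1C | intermediate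
6 | methyl (1R,2S,3R,5S,6R)-5-hydroxy-1,3,6-trimethylbicyclo[4.1.0]heptane-2-carboxylate (hydroxyl, 3-methyl and cyclopropane CH2 on one face; ester and both bridgehead methyls on the other) | COC(=O)[C@H]1[C@H](C)C[C@H](O)[C@]2(C)C[C@]12C | intermediate
7 | methyl (1R,2S,3R,6R)-1,3,6-trimethyl-5-oxobicyclo[4.1.0]heptane-2-carboxylate | COC(=O)[C@H]1[C@H](C)CC(=O)[C@]2(C)C[C@]12C | intermediate
8 | methyl (1R,2S,3R,6R)-1,3,6-trimethyl-5-{[(trifluoromethyl)sulfonyl]oxy}bicyclo[4.1.0]hept-4-ene-2-carboxylate | COC(=O)[C@H]1[C@H](C)C=C(OS(=O)(=O)C(F)(F)F)[C@]2(C)C[C@]12C | intermediate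
9 | methyl (1R,2S,3R,6S)-1,3,6-trimethylbicyclo[4.1.0]hept-4-ene-2-carboxylate (vinylcyclopropane) | COC(=O)[C@H]1[C@H](C)C=C[C@]2(C)C[C@]12C | intermediate
10 | acrolein | C=CC=O | starting material
11 | methyl (1S,2R,6R)-2,3,6-trimethyl-2-(4-oxobutyl)cyclohex-3-ene-1-carboxylate | COC(=O)[C@H]1[C@H](C)CC=C(C)[C@]1(C)CCCC=O | intermediate
12 | methyl (1S,2R,4aS,8aR)-5-hydroxy-2,4a,8a-trimethyldecahydronaphthalene-1-carboxylate (cis-fused, C-5 epimers) | COC(=O)[C@H]1[C@H](C)CC[C@]2(C)C(O)CCC[C@]12C | intermediate
13 | methyl (1S,2R,4aS,8aR)-2,4a,8a-trimethyl-5-oxodecahydronaphthalene-1-carboxylate | COC(=O)[C@H]1[C@H](C)CC[C@]2(C)C(=O)CCC[C@]12C | intermediate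
14 | methyl (1S,2R,4aS,8aR)-2,4a,8a-trimethyl-5-{[(trifluoromethyl)sulfonyl]oxy}-1,2,3,4,4a,7,8,8a-octahydronaphthalene-1-carboxylate | COC(=O)[C@H]1[C@H](C)CC[C@]2(C)C(OS(=O)(=O)C(F)(F)F)=CCC[C@]12C | intermediate
15 | 5-bromo-2-methylpent-2-ene | CC(C)=CCCBr | starting material
16 | (4-methylpent-3-en-1-yl)magnesium bromide | CC(C)=CCC[Mg]Br | intermediate
17 | methyl (1S,2R,4aR,8aR)-2,4a,8a-trimethyl-5-(4-methylpent-3-en-1-yl)-1,2,3,4,4a,7,8,8a-octahydronaphthalene-1-carboxylate | COC(=O)[C@H]1[C@H](C)CC[C@]2(C)C(CCC=C(C)C)=CCC[C@]12C | intermediate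
18 | (1S,2R,4aR,8aR)-2,4a,8a-trimethyl-5-(4-methylpent-3-en-1-yl)-1,2,3,4,4a,7,8,8a-octahydronaphthalene-1-carboxylic acid | OC(=O)[C@H]1[C@H](C)CC[C@]2(C)C(CCC=C(C)C)=CCC[C@]12C | intermediate
19 | (S)-glycidol | OC[C@H]1CO1 | starting material
20 | (R)-glycidyl acetate | CC(=O)OC[C@H]1CO1 | intermediate
21 | CNP0146255.1, (2S)-3-(acetyloxy)-2-hydroxypropyl ester of acid 18 | CC(=O)OC[C@H](O)COC(=O)[C@H]1[C@H](C)CC[C@]2(C)C(CCC=C(C)C)=CCC[C@]12C | target

## Step count and risks

Total step count: 13. Longest linear sequence: 12 steps (steps 1 to 11, then 13).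

Steps most likely to fail:

1. Step 7 (proposed new method). The hydrogen atom may go to C-5 instead of C-4, and the ring-fusion cyclopropane bond may open, which expands the ring. The tertiary radical may be intercepted by a second acrolein, or the primary radical may be reduced too early. The ring may also close to the trans fusion. Fallback, setting out from 6 and coming back at 13: 6 is converted with NaH, CS2 and MeI into the S-methyl xanthate F1. Bu3SnH, AIBN and excess acrylonitrile in benzene at 80 °C (Barton–McCombie radical generation, cyclopropane opening, Giese addition) should give the nitrile F2. A separate hydrogen-atom-transfer cyclization of the alkene onto the nitrile (Fe(acac)3, PhSiH3, EtOH, 60 °C), followed by hydrolysis of the imine, should give ketone 13; steps 4 to 8 are replaced.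

2. Step 1. The Michael addition may show low facial selectivity, the aldol may close in the other direction (acetyl methyl onto the ethyl ketone), or epimerization to the trans ester may be incomplete. Fallback, setting out from 1 and 2 and coming back at 5: NaOMe in MeOH gives the annulation product as a racemate, that is 4 together with the antipodal enone F3. Luche reduction gives 5 together with the antipodal alcohol F4. Amano lipase PS with vinyl acetate is expected, by the empirical rule for secondary alcohols, to acylate the (4R)-alcohol to the acetate F5 and leave 5, which is separated by chromatography.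

3. Step 13. The acetyl or the new acyl group may migrate to the secondary hydroxyl, the epoxide may be attacked at the internal carbon, or the hindered acid may react slowly. Fallback, setting out from 18 and coming back at 21: 18 is converted into its acid chloride ((COCl)2, cat. DMF) and acylates (R)-solketal (pyridine, DMAP) to the solketal ester F6. 80% aqueous AcOH at 40 °C removes the acetonide to give the diol monoester F7. AcCl with 2,4,6-collidine in CH2Cl2 at −78 °C should acetylate only the primary hydroxyl to give 21.

## Further compounds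

F1 | step 7 | methyl (1R,2S,3R,5S,6R)-1,3,6-trimethyl-5-{[(methylsulfanyl)carbonothioyl]oxy}bicyclo[4.1.0]heptane-2-carboxylate | COC(=O)[C@H]1[C@H](C)C[C@H](OC(=S)SC)[C@]2(C)C[C@]12C
F2 | step 7 | methyl (1S,2R,6R)-2-(3-cyanopropyl)-2,3,6-trimethylcyclohex-3-ene-1-carboxylate | COC(=O)[C@H]1[C@H](C)CC=C(C)[C@]1(C)CCCC#N
F3 | step 1 | methyl (1R,6S)-2,3,6-trimethyl-4-oxocyclohex-2-ene-1-carboxylate | COC(=O)[C@@H]1[C@@H](C)CC(=O)C(C)=C1C
F4 | step 1 | methyl (1R,4R,6S)-4-hydroxy-2,3,6-trimethylcyclohex-2-ene-1-carboxylate | COC(=O)[C@@H]1[C@@H](C)C[C@@H](O)C(C)=C1C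
F5 | step 1 | methyl (1R,4R,6S)-4-(acetyloxy)-2,3,6-trimethylcyclohex-2-ene-1-carboxylate | COC(=O)[C@@H]1[C@@H](C)C[C@@H](OC(C)=O)C(C)=C1C
F6 | step 13 | [(4S)-2,2-dimethyl-1,3-dioxolan-4-yl]methyl (1S,2R,4aR,8aR)-2,4a,8a-trimethyl-5-(4-methylpent-3-en-1-yl)-1,2,3,4,4a,7,8,8a-octahydronaphthalene-1-carboxylate | CC1(C)OC[C@@H](COC(=O)[C@H]2[C@H](C)CC[C@]3(C)C(CCC=C(C)C)=CCC[C@]23C)O1
F7 | step 13 | (2S)-2,3-dihydroxypropyl (1S,2R,4aR,8aR)-2,4a,8a-trimethyl-5-(4-methylpent-3-en-1-yl)-1,2,3,4,4a,7,8,8a-octahydronaphthalene-1-carboxylate | OC[C@H](O)COC(=O)[C@H]1[C@H](C)CC[C@]2(C)C(CCC=C(C)C)=CCC[C@]12C
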